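The rate constants are made up; no experiment stands behind them.

Two things are asked of these flasks, a row of link yields and its shape, and both hang on one ratio to watch during the run.

    first end groups + second end groups ⇌ links + by-product (K1 = 13, k1 = 0.80 /M/s)
    second end groups + links → over-reaction product (k2 = 1.1 /M/s)
    first end groups + by-product → side product (k3 = 0.64 /M/s)

| flask | first end groups | second end groups | time |
|---|---|---|---|
| Saturday's | 15 mM | 5.00 mM | 2.0 min |
| Monday's | 15 mM | 15.0 mM | 2.0 min |
| Friday's | 15 mM | 50.0 mM | 2.0 min |
| Tuesday's | 15 mM | 150 mM | 2.0 min |
| Wednesday's | 15 mM | 400 mM | 2.0 min |

- amount of links at the end, in percent of the first end groups charged for Saturday's, Monday's, Friday's, Tuesday's, Wednesday's, in this order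
- the shape of the row from first to last (falls all the way / rises, then falls / rises all the way / falls, then rises / hardly changes)

- "hardly changes" means that all values lie within two and a half points (for a concentration: within two and a half percent of the largest)
- run time (Saturday's): 2.0 min
- a step back or a flat step of under half a point counts as no turn

I divide one rate by another. The forward first step makes links at a rate of its constant times c(first end groups) times c(second end groups), and the second step uses them at its constant times c(second end groups) times c(links). In this quotient c(second end groups) cancels and time drops out. I set the return aside, since its constant of 0.0615 /M/s stands against 1.1 /M/s for the second step. So links rise while c(links)/c(first end groups) lies below the turning ratio, the forward constant of the first step over the constant of the second, 0.727, and they fall above it.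

Now I turn the settings by hand. First, a low charge of second end groups: in Saturday's flask they are the limiting reagent, and links stay under 0.333 of the first end groups charged. With the third step aside, the ratio in Saturday's flask can end no higher than 0.500, its value if every second end group became a link, and this bound lies below the turn, so I expect links in Saturday's flask still to be rising.

Second, time, at equal charges: in Monday's flask simple second-order decay leaves 41.0% of the first end groups after 2.0 min. The turn lies at 42.8% left. So Monday's flask ends near the top of its curve, and with the third step aside that top gives 0.311 of the charge as a ceiling.

Third, a large excess: in Tuesday's flask the decay of links is pseudo-first-order, with a half-life near 4.20 s, far shorter than the run, so I expect next to nothing there and in Wednesday's flask. By the same simple decay, an equal charge reaches that turn at the end of the run at 13.9 mM, higher than Saturday's charge and lower than Wednesday's. My row therefore rises, then falls, with its top at Monday's flask.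

The forecast gives 17.5%, 26%, 6%, 0.002% and 0%, shaped rises, then falls, “leaving a peak near equal charges”. The flasks give 18.0%, 27.7%, 6.15%, 0% and 0%, so the row rises, then falls.

In Saturday's flask at 2.00 min, c(links)/c(first end groups) reads 0.261, lower than the turning ratio of 0.727, and links are made 2.71 times as fast as they are used up. In Monday's flask the same ratio goes from 0.499 at 1.00 min to 0.808 at 2.00 min, while links go from 26.7% to 27.7% and stand at 14.1% after 20.0 min.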